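**Retrosynthetic overview**
1. Zeylenone 16 is traced back to its 1,6-O-isopropylidene derivative 15, so only a ketal hydrolysis follows the key step.
2. The key disconnection is C4–C5. C4 is the β-carbon of the C2 enone and C5 is a former aldehyde carbon, so both are acceptor carbons. They are joined by polarity reversal: BzBr adds across the C5 aldehyde, and the bromide gives a nucleophilic α-benzoyloxy radical. This radical closes onto an (E)-β-stannyl enone and ejects Bu3Sn•.
3. The enabling feature is the cis-diol C1–OH/C6–OH. Tied into a 1,3-dioxolane ring, it holds the C2 acyl arm and C5 on one face. The C5–O–benzoyl group of the target is also the substituent that makes C5 a nucleophilic radical.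
4. Acyclic precursor 12 comes from D-mannose diacetonide, whose sugar C2/C3 become C1/C6. A formaldehyde aldol sets quaternary C1, ethynyl Grignard addition plus hydrostannation supply C3–C4, and periodate excises sugar C5/C6 to reveal C5 as the aldehyde.
5. Ring order: the temporary dioxolane is present from 1, the cyclohexenone forms in step 7, and the dioxolane is removed in step 8.

Key step: step 7

Remark on the chemistry: C1–C6 denote the zeylenone ring (C1 = tertiary carbinol carbon bearing CH2OBz, C2 = ketone, C3=C4 = alkene, C5 = CHOBz, C6 = CHOH). "Sugar C-n" is mannose numbering. Epimer mixtures at centres that are destroyed later (the propargylic carbinol and the bromide-bearing carbon) are assumed to be carried on unseparated.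

Step 1
Reactants: 1 2,3:5,6-di-O-isopropylidene-α-D-mannofuranose; 2 formaldehyde
Product: 3 2-C-(hydroxymethyl)-2,3:5,6-di-O-isopropylidene-D-mannofuranose (anomer mixture; CH2OH takes the place of H-2)
Conditions: 37 % aq. CH2O, K2CO3, MeOH, reflux
Reagents that add atoms: formaldehyde, C=O
Why: Crossed aldol of the ring-opened aldehyde enolate with formaldehyde; the electrophile enters the dioxolane enolate anti to the sugar C4 side chain, so the formyl group stays cis to O4 and recloses to the cis-fused lactol, which sets the quaternary centre (future C1, S) and shields the aldehyde from Cannizzaro reduction.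

Step 2
Reactants: 3 branched lactol; 4 ethynylmagnesium bromide
Product: 5 alkynyl triol (1,2-dideoxy-4-C-(hydroxymethyl)-4,5:7,8-di-O-isopropylidene-oct-1-ynitol, D-manno stereocentres retained, both epimers at the propargylic carbinol)
Conditions: HC≡CMgBr (5 equiv), THF, 0 °C to rt; aq. NH4Cl
Reagents that add atoms: ethynylmagnesium bromide, C#C[Mg]Br
Why: Grignard addition to the open-chain aldehyde in equilibrium with the magnesium lactolate (two equivalents are spent on the OH groups); the new carbinol centre needs no control because step 5 oxidises it.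

Step 3
Reactants: 5 alkynyl triol; 6 benzoyl chloride
Product: 7 alkynyl diol monobenzoate (CH2OH of 5 converted into CH2OBz)
Conditions: BzCl (1.05 equiv), pyridine, CH2Cl2, −30 to 0 °C
Reagents that add atoms: benzoyl chloride, O=C(Cl)c1ccccc1
Why: Kinetically selective acylation of the only primary hydroxyl, since both secondary carbinols are flanked by a fully substituted carbon or by dioxolane carbons.

Step 4
Reactants: 7 alkynyl diol monobenzoate; 8 tributyltin hydride
Product: 9 (E)-γ-hydroxy vinylstannane diol (Bu3Sn on the terminal carbon)
Conditions: Bu3SnH (1.2 equiv), PdCl2(PPh3)2 (2 mol %), THF, 0 °C to rt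
Reagents that add atoms: tributyltin hydride, CCCC[SnH](CCCC)CCCC
Why: Palladium-catalysed syn-hydrostannation of a terminal propargylic alcohol; the bulky, fully substituted neighbour directs tin to the terminus and syn addition fixes the E geometry.

Step 5
Reactants: 9 (E)-γ-hydroxy vinylstannane diol
Product: 10 [(4S,5S)-5-{(R)-[(4R)-2,2-dimethyl-1,3-dioxolan-4-yl](hydroxy)methyl}-2,2-dimethyl-4-[(E)-3-(tributylstannyl)prop-2-enoyl]-1,3-dioxolan-4-yl]methyl benzoate
Conditions: MnO2 (activated, excess), CH2Cl2, rt
Reagents that add atoms: none
Why: MnO2 oxidises only the allylic carbinol, a known route to β-stannyl enones, and leaves the isolated secondary OH, the C–Sn bond and the ester untouched.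

Step 6
Reactants: 10 (E)-β-stannyl enone
Product: 12 [(4S,5R)-5-formyl-2,2-dimethyl-4-[(E)-3-(tributylstannyl)prop-2-enoyl]-1,3-dioxolan-4-yl]methyl benzoate, via enone triol 11 (not isolated)
Conditions: AcOH/H2O 4:1, 30 °C; evaporate with PhMe; NaIO4 (2.2 equiv), THF/pH 7 phosphate buffer, 0 °C
Reagents that add atoms: none
Why: The terminal dioxolane hydrolyses faster than the internal, fully substituted and electron-poor one, and Malaprade cleavage of the resulting 4,5,6-triol with two equivalents of periodate excises sugar C5 and C6, leaving sugar C4 as the C5 aldehyde under neutral conditions that should not epimerise C6.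

Step 7
Reactants: 12 keto aldehyde; 13 benzoyl bromide
Product: 15 1,6-O-isopropylidene-zeylenone (cis-fused dioxolane on C1–O/C6–O, C5–OBz trans to C6–O; 1S,5R,6S), via bromo benzoate 14 (not isolated)
Conditions: BzBr (1.1 equiv), Zn(OTf)2 (2 mol %), 2,6-di-tert-butyl-4-methylpyridine (0.2 equiv), PhH, rt; dilute to 0.01 M, (Bu3Sn)2 (10 mol %), sunlamp (Pyrex), 30 °C
Reagents that add atoms: benzoyl bromide, O=C(Br)c1ccccc1
Why: Proposed new method: benzoyl bromide adds across the C5 aldehyde (known Zn(OTf)2-catalysed 1-bromoalkyl ester formation) to give 14 as an epimer mixture, Bu3Sn• from photolysed (Bu3Sn)2 abstracts bromine, the planar nucleophilic α-benzoyloxy radical at C5 attacks C4 (the tin-bearing β-carbon of the C2 enone), and the resulting C3 α-keto radical ejects Bu3Sn• by β-scission, which re-creates C3=C4 as the ring cis-alkene and carries the chain without any hydrogen donor, so premature reduction of the C5 radical is excluded. The closest known reaction types are tin-mediated cyclisations of aldehyde-derived 1-bromoalkyl esters used as ketyl equivalents, Giese additions of α-oxygenated (glycosyl) radicals to enones, and the intermolecular radical addition–elimination of alkyl halides with β-tributylstannyl acrylates and enones; merging them into a ring closure is the new element. The carbocycle closes in the 6-endo-trig mode, the normal mode when the acceptor carbonyl lies inside the forming ring, because the 5-exo alternative would attack the α-carbon C3 (small LUMO coefficient) and give a non-stabilised radical that cannot lose tin. The new stereocentre C5 is controlled by C6 and C1 through a chair-like transition state on the cis-fused dioxolane in which CH2OBz and the C6–O bond are equatorial (C6–O antiperiplanar to the forming bond) and the benzoyloxy group takes the pseudo-equatorial site away from the fully substituted C1, which places it trans to the C6 oxygen (5R); both epimers of 14 converge on this outcome. The step needs BzBr to attack the aldehyde rather than the ketal, the ketone or the C–Sn bond, which is secured by the higher electrophilicity of the α-oxygenated aldehyde, by the three acyl-type groups that deactivate the dioxolane oxygens and by the electron-poor stannyl enone (the hindered pyridine traps HBr); it also needs cyclisation to outrun oligomerisation, which is secured by high dilution, by the dioxolane holding both arms on one face and by the E geometry, which leaves only hydrogen on the inner side of C4.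

Step 8
Reactants: 15 1,6-O-isopropylidene-zeylenone
Product: 16 zeylenone, [(1S,5R,6S)-5-(benzoyloxy)-1,6-dihydroxy-2-oxocyclohex-3-en-1-yl]methyl benzoate
Conditions: TFA/H2O 9:1, CH2Cl2, 0 °C to rt
Reagents that add atoms: none
Why: Acid hydrolysis of the ketal; both benzoates and the γ-acyloxy enone tolerate aqueous TFA (base is avoided) and no stereocentre is touched.

**Compound list**
1 | 2,3:5,6-di-O-isopropylidene-α-D-mannofuranose | O[C@H]1O[C@H]([C@H]2COC(C)(C)O2)[C@@H]2OC(C)(C)O[C@H]12 | starting material
2 | formaldehyde | C=O | starting material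
3 | 2-C-(hydroxymethyl)-2,3:5,6-di-O-isopropylidene-D-mannofuranose (anomer mixture) | OC1O[C@H]([C@H]2COC(C)(C)O2)[C@@H]2OC(C)(C)O[C@]12CO | intermediate
4 | ethynylmagnesium bromide | C#C[Mg]Br | starting material
5 | alkynyl triol (carbinol epimers) | C#CC(O)[C@@]1(CO)OC(C)(C)O[C@H]1[C@H](O)[C@H]1COC(C)(C)O1 | intermediate
6 | benzoyl chloride | O=C(Cl)c1ccccc1 | starting material
7 | alkynyl diol monobenzoate | C#CC(O)[C@@]1(COC(=O)c2ccccc2)OC(C)(C)O[C@H]1[C@H](O)[C@H]1COC(C)(C)O1 | intermediate
8 | tributyltin hydride | CCCC[SnH](CCCC)CCCC | starting material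
9 | (E)-γ-hydroxy vinylstannane diol | CCCC[Sn](CCCC)(CCCC)/C=C/C(O)[C@@]1(COC(=O)c2ccccc2)OC(C)(C)O[C@H]1[C@H](O)[C@H]1COC(C)(C)O1 | intermediate
10 | (E)-β-tributylstannyl enone | CCCC[Sn](CCCC)(CCCC)/C=C/C(=O)[C@@]1(COC(=O)c2ccccc2)OC(C)(C)O[C@H]1[C@H](O)[C@H]1COC(C)(C)O1 | intermediate
11 | enone triol | CCCC[Sn](CCCC)(CCCC)/C=C/C(=O)[C@@]1(COC(=O)c2ccccc2)OC(C)(C)O[C@H]1[C@H](O)[C@H](O)CO | intermediate
12 | keto aldehyde, [(4S,5R)-5-formyl-2,2-dimethyl-4-[(E)-3-(tributylstannyl)prop-2-enoyl]-1,3-dioxolan-4-yl]methyl benzoate | CCCC[Sn](CCCC)(CCCC)/C=C/C(=O)[C@@]1(COC(=O)c2ccccc2)OC(C)(C)O[C@H]1C=O | intermediate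
13 | benzoyl bromide | O=C(Br)c1ccccc1 | starting material
14 | 1-bromoalkyl benzoate (epimers at the bromide carbon) | CCCC[Sn](CCCC)(CCCC)/C=C/C(=O)[C@@]1(COC(=O)c2ccccc2)OC(C)(C)O[C@H]1C(Br)OC(=O)c1ccccc1 | intermediate
15 | 1,6-O-isopropylidene-zeylenone | O=C(OC[C@]12OC(C)(C)O[C@H]1[C@H](OC(=O)c1ccccc1)C=CC2=O)c1ccccc1 | intermediate
16 | zeylenone | O=C(OC[C@@]1(O)C(=O)C=C[C@@H](OC(=O)c2ccccc2)[C@@H]1O)c1ccccc1 | target

Total step count: 8. Longest linear sequence: 8 (from 1).

**Steps most likely to fail**

1. Step 7 (proposed method). Closure at the tin-bearing carbon may be too slow, so that oligomerisation takes over. The acyl bromide may open the dioxolane, or facial selectivity at C5 may be poor. The fallback forms the same bond by known chemistry and sets out from 7.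
   - MnO2 should give the ynone F1.
   - H5IO6 in EtOAc hydrolyses the terminal dioxolane and effects the double glycol cleavage in one flask, which should give the ynone aldehyde F2.
   - NaI/AcOH (anti hydroiodination) should give the (Z)-β-iodo enone aldehyde F3.
   - An intramolecular Nozaki–Hiyama–Kishi reaction (CrCl2, catalytic NiCl2, DMF, high dilution) turns C4 into a vinylchromium nucleophile that adds to the C5 aldehyde.
   - The trans allylic alcohol F4 is benzoylated directly (BzCl, pyridine).
   - The cis allylic alcohol F5 is esterified with inversion (Mitsunobu reaction: PPh3, DIAD, PhCO2H).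
   - Both alcohols come back to the route at 15.

2. Step 6. Protodestannylation in the aqueous acid, loss of the internal dioxolane, or slow glycol cleavage caused by ring–chain tautomerism of the γ-hydroxy enone may erode the step. The fallback sets out from 7 and moves the acid treatment ahead of the introduction of tin. Aqueous AcOH should give the alkynyl tetraol F6. Hydrostannation as in step 4 should give the stannyl tetraol F7. MnO2 oxidation of its allylic carbinol comes back to the route at 11, which then meets only buffered NaIO4.

3. Step 4. Poor regioselectivity (tin delivered to the internal alkyne carbon) or consumption of Bu3SnH by dimerisation may occur. The fallback sets out from 3 and brings in the two-carbon unit with tin and geometry already in place. (E)-2-(Tributylstannyl)vinyllithium, made from (E)-1,2-bis(tributylstannyl)ethene and n-BuLi, is added in excess in THF at −78 °C to rt. This should give the stannyl triol F8. Selective benzoylation of its primary hydroxyl with 6, as in step 3, comes back to the route at 9.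

**Further compounds**
F1 | step 7 | ynone | C#CC(=O)[C@@]1(COC(=O)c2ccccc2)OC(C)(C)O[C@H]1[C@H](O)[C@H]1COC(C)(C)O1
F2 | step 7 | ynone aldehyde | C#CC(=O)[C@@]1(COC(=O)c2ccccc2)OC(C)(C)O[C@H]1C=O
F3 | step 7 | (Z)-β-iodo enone aldehyde | I/C=C\C(=O)[C@@]1(COC(=O)c2ccccc2)OC(C)(C)O[C@H]1C=O
F4 | step 7 | trans allylic alcohol (C5–OH trans to C6–O) | O=C(OC[C@]12OC(C)(C)O[C@H]1[C@H](O)C=CC2=O)c1ccccc1
F5 | step 7 | cis allylic alcohol (C5–OH cis to C6–O) | O=C(OC[C@]12OC(C)(C)O[C@H]1[C@@H](O)C=CC2=O)c1ccccc1
F6 | step 6 | alkynyl tetraol | C#CC(O)[C@@]1(COC(=O)c2ccccc2)OC(C)(C)O[C@H]1[C@H](O)[C@H](O)CO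
F7 | step 6 | stannyl tetraol | CCCC[Sn](CCCC)(CCCC)/C=C/C(O)[C@@]1(COC(=O)c2ccccc2)OC(C)(C)O[C@H]1[C@H](O)[C@H](O)CO
F8 | step 4 | stannyl triol | CCCC[Sn](CCCC)(CCCC)/C=C/C(O)[C@@]1(CO)OC(C)(C)O[C@H]1[C@H](O)[C@H]1COC(C)(C)O1
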